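## Structural features

The target is a germacranolide: a ten-membered carbocycle (C1–C10) fused across C6 (oxygen) and C7 (C11, with methylene C13 and carbonyl C12) to a trans α-methylene-γ-butyrolactone. Both ring alkenes are trisubstituted and cis inside the ring: C4=C5 (Z, methyl C15 on C4, the geometry of nerol) and C1=C10 (C2 and C9 on the same side, formyl C14 on C10; E only because the formyl group outranks C9). Four contiguous stereocentres run from C6 to C9 (6R,7S,8S,9S). H6 and H7 are trans on the lactone, the C7–C11 bond and O8 are anti along the ring, and the C8 (2S)-2-methylbutanoate and the free C9 hydroxyl are syn (threo). A fifth centre lies in the acyl group. The fragile parts are the exocyclic Michael acceptor of the lactone, the γ-hydroxy enal, the 1,2-acyloxy alcohol (acyl migration, and translactonisation whenever O8 is free), the α-centre of the ester and the two cis alkenes. The real difficulty is a strained medium ring with two in-ring cis alkenes next to the C6–C9 array, closed without damage to lactone and ester. The feature exploited is the allylic carbinol C9 bonded to C10 of the C1=C10 alkene. It is the retron of a C10 alkenyl metal adding to a C9 aldehyde, and the in-ring cis geometry of C1=C10 can be fixed beforehand in an acyclic (Z)-2-iodoalkene.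

## Logic of the disconnections

From 30 to 29 and 28 only the oxidation level and protection of C14 change (the C14=O π bond, then the O14–Si bond). An enal would not survive an alkenylchromium, whereas a silyl ether does. The gain is that aldehyde-level C14 never meets a nucleophile. The demand is an oxidant that takes the primary C14 hydroxyl of 29 and leaves the secondary C9 hydroxyl, and a desilylation that does not move the C8 acyl group.

28 is cut at C9–C10, which opens the ten-membered ring to 26 (through 27). The cut is placed there because C9 is a carbinol on an alkene carbon, and because the awkward cis geometry of C1=C10 can then be set in an open chain. The gain is an acyclic precursor whose three stereocentres C6–C8 already exist. The demand is closure of a medium ring in competition with oligomerisation, addition to the aldehyde only, and the syn 8,9-relationship, which runs against open-chain Felkin control.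

26 goes back through 25 and 24 to 21 and 22 by cutting the acyl–O8 bond and adjusting C9 (aldehyde, alcohol, silyl ether). 21 goes back through 20 to 19 by cutting the O9–Si bond and the two acetal C–O bonds. The acid is attached late so that its α-centre sees few steps, and C8/C9 are carried as one acetal as long as possible. The demand is clean differentiation of the primary and secondary hydroxyls of 20, no acyl migration in 25, and a silyl group at O14 that outlasts the acid used on the acetal.

19 is cut at C6–C7 and at the lactone bond O6–C12, which gives 12 and 16. This is the most convergent cut: two fragments of similar size, the lactone and two stereocentres made in one operation. The demand is anti addition (trans lactone), the correct alkene face of the allyl unit relative to the C8 centre, and an untouched C10–I bond, hence no nickel.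

16 goes back to 15 by moving the leaving group from C13 to the carbinol oxygen on C7 (allylic transposition). 15 is cut at C7–C11 into 13 and 14. C8 then comes from the chiral pool with the right configuration. The demand is that the acetal centre is not epimerised and that the bromide is formed as the conjugated Z isomer.

12 goes back through 11, 10, 9 and 8 by changing the C6 and C14 oxidation levels and cutting the C10–I bond to 7. 7 is cut at C1=C10 into 5 and 6. The iodine is introduced on an E enal because addition–elimination places it cis to C2. The demand is a protecting group on O6 orthogonal to the O14 silyl ether, and a mild last oxidation that keeps the C4=C5 Z geometry of a neral-type enal.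

5 goes back through 4 and 3 to 2 and 1 by cutting the remote double bond of 1 between C1 and the isopropylidene carbon. 1 supplies C1–C6, C15 and the Z alkene ready-made. The demand is selective oxidation of the remote alkene beside the allylic C4=C5 alkene.

## Other disconnections considered

Alternative 1: The cut removes the lactone carbonyl, that is the bonds C11–C12 and C12–O6. In the forward sense the ready ten-membered ethynyl carbinol A2 (C6–OH, C7–C≡CH) would be cyclocarbonylated with PdCl2(PPh3)2 and SnCl2 under CO to the bis-silyl lactone A1.
- In favour: the Michael acceptor appears at the very end. Here the alternative is better than the chosen plan, which carries the methylene lactone through eight steps, two of them with chromium reagents. Cyclocarbonylation of 3-butyn-1-ols is an established reaction type and gives the exocyclic alkene directly.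
- Against: the cut does not form the carbocycle. The ten-membered ring with trans C6–OH and C7-ethynyl must first be closed by some other C–C bond, so the hard problem is only postponed. The C6 hydroxyl of A2 is allylic to a trisubstituted alkene and can ionise under the Lewis-acidic palladium/tin conditions, with loss of the C6 configuration or of the C4=C5 geometry. An extra silyl group on O9 has to be put on and taken off.
- Comparison: in structure, the chosen plan uses the lactone as a turn element during ring closure and this alternative gives that up. In mechanism, the acylpalladium step needs the hydroxyl and alkyne gauche on a medium ring whose conformation is not known, while the chromium addition needs only proximity of C9 and C10. In step economy it is equal after the key step at best (desilylation, oxidation) and longer before it.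

Alternative 2: The cut is C2–C3, with a nitrogen inserted between the two carbons. The eleven-membered secondary amine A4 would be treated with an anomeric amide, nitrogen would leave as N2, and the two carbon radicals would recombine to the carbocycle A3.
- In favour: the ring is first closed as an amine by C–N bond formation, which is easier than medium-ring C–C closure. The new bond is remote from C6–C9, so the ring-forming step creates no stereocentre. On this point the alternative is better than the chosen plan, whose ring closure must also set C9.
- Against: both radicals are allylic (C2 next to C1=C10, C3 next to C4=C5). Recombination at the transposed ends C10 or C5 would give smaller rings, and each allyl radical can lose the cis geometry that both ring alkenes need. A3 still lacks the lactone, so the carbonylation of Alternative 1 and several deprotections follow.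
- Comparison: the chosen plan fixes both alkene geometries in open-chain intermediates and never puts them at risk. In mechanism a radical pair in a strained ring is harder to direct than a polar 1,2-addition. In step economy this is the longest of the four plans.

Alternative 3: The cut is C7–C8, with C13 reconnected to O8. In the thirteen-membered keto ether A6 the C8 enolate (between the C9 ketone and the ether oxygen) would attack butenolide carbon C7 while the C13–O bond breaks, giving the hydroxy ketone A5.
- In favour: one step forms C7–C8, sets C7 and C8, releases the exocyclic methylene and the free C8 hydroxyl, and contracts the ring from thirteen to ten. In bond-forming economy this is better than the chosen plan. A thirteen-membered ether is also easier to close than a ten-membered carbocycle.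
- Against: ketone enolates are reluctant partners in [2,3]-Wittig shifts. The proton at C6 (γ-position of the butenolide) is comparably acidic, and its removal destroys the C6 centre. The face selection depends on an unknown transannular conformation. A5 is an α-hydroxy ketone that can epimerise at C8, and its alkoxide can translactonise.
- Comparison: C9 must afterwards be set by ketone reduction, which is no more certain than the chromium addition, so the plans are equal on that point. After the key step four operations remain (acylation, reduction, desilylation, oxidation) against two in the chosen plan. The synthesis of A6 with both Z alkenes is not shorter than that of 26.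

Key step: step 18

Remark: the configurations written for the seco aldehyde and for the cyclised product agree with the target at C6–C9 and in both alkene geometries, so no structure needed correction. The one change is that O14 is carried as its tert-butyldiphenylsilyl ether, because a tert-butyldimethylsilyl ether is unlikely to outlast the acid needed for the acetal (step 13) and for the triethylsilyl ether (step 16). Germacranolide numbering is used throughout (the CH2OH carbon of nerol is C6; its isopropylidene carbon is lost next to C1).

## Route

Step 1
Reactants: 1 nerol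
Product: 2 neryl acetate
Conditions: Ac2O, pyridine, DMAP (cat.), CH2Cl2, 0 °C to rt
Reagents that add atoms: acetic anhydride, CC(=O)OC(C)=O
Why: DMAP-catalysed acetylation of the primary allylic alcohol; the acetate masks O6 and deactivates the C4=C5 alkene for step 2.

Step 2
Reactants: 2 neryl acetate
Product: 3 (2Z)-6,7-epoxy-3,7-dimethyloct-2-en-1-yl acetate
Conditions: mCPBA (1.05 equiv), CH2Cl2, 0 °C
Reagents that add atoms: 3-chloroperoxybenzoic acid, O=C(OO)c1cccc(Cl)c1
Why: Prilezhaev epoxidation is fastest at the most electron-rich alkene, the remote isopropylidene double bond; C4=C5 is deactivated by the allylic acetate. The new centre is racemic and is destroyed in step 3.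

Step 3
Reactants: 3 (2Z)-6,7-epoxy-3,7-dimethyloct-2-en-1-yl acetate
Product: 5 (2Z)-3-methyl-6-oxohex-2-en-1-yl acetate, via diol 4 (not isolated)
Conditions: H5IO6 (1.2 equiv), THF/H2O, 0 °C to rt
Reagents that add atoms: water, O (its oxygen enters diol 4 at the tertiary carbon and leaves with acetone)
Why: Acid-mediated opening of the epoxide by water gives diol 4, which periodate cleaves (Malaprade glycol cleavage) to the C1 aldehyde and acetone; the allylic acetate and the Z alkene are inert to H5IO6 at this temperature.

Step 4
Reactants: 5 (2Z)-3-methyl-6-oxohex-2-en-1-yl acetate; 6 (triphenylphosphoranylidene)acetaldehyde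
Product: 7 (2Z,6E)-3-methyl-8-oxoocta-2,6-dien-1-yl acetate
Conditions: 6 (1.1 equiv), toluene, 80 °C
Reagents that add atoms: none
Why: Wittig reaction of the stabilised formyl ylide forms C1=C10 as the E enal (reversible oxaphosphetane formation, thermodynamic control); only a small excess of 6 is used to limit a second homologation.

Step 5
Reactants: 7 (2Z,6E)-3-methyl-8-oxoocta-2,6-dien-1-yl acetate
Product: 8 (2Z,6Z)-7-iodo-3-methyl-8-oxoocta-2,6-dien-1-yl acetate
Conditions: I2 (1.5 equiv), K2CO3, DMAP (0.2 equiv), THF/H2O 1:1, rt
Reagents that add atoms: iodine, II
Why: Morita–Baylis–Hillman-type α-iodination: DMAP adds to C1, the enolate is iodinated at C10 and DMAP is expelled. This gives the (Z)-2-iodoenal with iodine cis to C2, the position C9 takes later.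

Step 6
Reactants: 8 (2Z,6Z)-7-iodo-3-methyl-8-oxoocta-2,6-dien-1-yl acetate
Product: 9 (2Z,6Z)-8-hydroxy-7-iodo-3-methylocta-2,6-dien-1-yl acetate
Conditions: NaBH4, CeCl3·7H2O, MeOH, −40 °C
Reagents that add atoms: none
Why: Luche reduction gives clean 1,2-reduction of the cerium-activated aldehyde; the alkenyl iodide and the acetate are untouched at low temperature.

Step 7
Reactants: 9 (2Z,6Z)-8-hydroxy-7-iodo-3-methylocta-2,6-dien-1-yl acetate
Product: 10 (2Z,6Z)-8-[(tert-butyldiphenylsilyl)oxy]-7-iodo-3-methylocta-2,6-dien-1-yl acetate
Conditions: TBDPSCl, imidazole, CH2Cl2, 0 °C to rt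
Reagents that add atoms: tert-butyl(chloro)diphenylsilane, CC(C)(C)[Si](Cl)(c1ccccc1)c1ccccc1
Why: Silylation of the primary allylic alcohol through the N-silylimidazolium; this silyl ether is chosen because it withstands the acid of steps 13 and 16.

Step 8
Reactants: 10 (2Z,6Z)-8-[(tert-butyldiphenylsilyl)oxy]-7-iodo-3-methylocta-2,6-dien-1-yl acetate
Product: 11 (2Z,6Z)-8-[(tert-butyldiphenylsilyl)oxy]-7-iodo-3-methylocta-2,6-dien-1-ol
Conditions: K2CO3 (0.2 equiv), MeOH, 0 °C
Reagents that add atoms: none
Why: Zemplén-type transesterification with methanol removes the acetate; the silyl ether and the alkenyl iodide are stable to K2CO3 in methanol.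

Step 9
Reactants: 11 (2Z,6Z)-8-[(tert-butyldiphenylsilyl)oxy]-7-iodo-3-methylocta-2,6-dien-1-ol
Product: 12 (2Z,6Z)-8-[(tert-butyldiphenylsilyl)oxy]-7-iodo-3-methylocta-2,6-dienal
Conditions: TEMPO (0.1 equiv), PhI(OAc)2 (1.1 equiv), CH2Cl2, 0 °C
Reagents that add atoms: none
Why: Oxoammonium oxidation of the primary allylic alcohol stops at the aldehyde under nearly neutral conditions, which is what a Z enal of the neral type needs to keep its geometry; 12 is used at once.

Step 10
Reactants: 13 (R)-2,3-O-isopropylideneglyceraldehyde; 14 ethyl acrylate
Product: 15 ethyl 2-{[(4R)-2,2-dimethyl-1,3-dioxolan-4-yl](hydroxy)methyl}prop-2-enoate (both carbinol epimers)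
Conditions: DABCO (0.5 equiv), dioxane/H2O 1:1, rt
Reagents that add atoms: none
Why: Morita–Baylis–Hillman reaction: DABCO adds to the acrylate and the zwitterionic enolate attacks the aldehyde, forming C7–C11. The carbinol centre need not be controlled because it becomes sp2 in step 11, and the acetal centre (future C8) is not touched.

Step 11
Reactants: 15 ethyl 2-{[(4R)-2,2-dimethyl-1,3-dioxolan-4-yl](hydroxy)methyl}prop-2-enoate
Product: 16 ethyl (2Z)-2-(bromomethyl)-3-[(4S)-2,2-dimethyl-1,3-dioxolan-4-yl]prop-2-enoate
Conditions: NBS, Me2S, CH2Cl2, 0 °C to rt
Reagents that add atoms: N-bromosuccinimide, O=C1CCC(=O)N1Br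
Why: Corey–Kim-type activation turns the hydroxyl into an alkoxysulfonium leaving group and bromide attacks the terminal methylene in an SN2′ sense, giving the conjugated trisubstituted bromide with C8 trans to the ester. The nearly neutral medium spares the acetonide.

Step 12
Reactants: 12 (2Z,6Z)-8-[(tert-butyldiphenylsilyl)oxy]-7-iodo-3-methylocta-2,6-dienal; 16 ethyl (2Z)-2-(bromomethyl)-3-[(4S)-2,2-dimethyl-1,3-dioxolan-4-yl]prop-2-enoate
Product: 19 trans α-methylene lactone with 8,9-acetonide, via allylchromium dichloride 17 (not isolated), via anti hydroxy ester 18 (not isolated)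
Conditions: CrCl2 (4 equiv, nickel-free), 16 (1.5 equiv), THF, 0 °C to rt; then PPTS (cat.), CH2Cl2, rt
Reagents that add atoms: none
Why: Nozaki–Hiyama allylation in its 2-(alkoxycarbonyl)allyl form (Dreiding–Schmidt lactone synthesis): two CrCl2 reduce the allylic bromide to 17, whose alkene isomers interconvert by 1,3-metal shift and which adds through C7 in a chair with the C5 chain and C8 both equatorial (anti adduct 18, hence the trans lactone). The aldehyde enters the alkene face anti to the C8–C9 bond, with H8 in the alkene plane (allylic strain) and the C8–O bond kept out of the antiperiplanar position, which sets C7 and with it C6 as in 30. Without a nickel salt divalent chromium does not insert into the C10–I bond.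

Step 13
Reactants: 19 trans α-methylene lactone with 8,9-acetonide
Product: 20 8,9-diol lactone
Conditions: AcOH/H2O 4:1, 40 °C
Reagents that add atoms: none
Why: Acid-catalysed hydrolysis of the terminal isopropylidene acetal; the tert-butyldiphenylsilyl ether, the lactone and the alkenyl iodide tolerate aqueous acetic acid, and the weakly acidic medium does not promote attack of O8 on C12.

Step 14
Reactants: 20 8,9-diol lactone
Product: 21 9-O-triethylsilyl ether of 20
Conditions: TESCl (1.05 equiv), imidazole, CH2Cl2, −40 °C
Reagents that add atoms: chlorotriethylsilane, CC[Si](Cl)(CC)CC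
Why: Kinetic silylation takes the primary C9 hydroxyl and leaves the hindered secondary C8 hydroxyl free.

Step 15
Reactants: 21 9-O-triethylsilyl ether of 20; 22 (S)-2-methylbutanoic acid
Product: 24 8-O-[(2S)-2-methylbutanoyl] 9-O-triethylsilyl lactone, via mixed anhydride 23 (not isolated)
Conditions: 22, 2,4,6-Cl3C6H2COCl, Et3N, toluene, rt; then 21, DMAP, rt
Reagents that add atoms: 2,4,6-trichlorobenzoyl chloride, O=C(Cl)c1c(Cl)cc(Cl)cc1Cl (its acyl group is present in 23 only)
Why: Yamaguchi esterification: DMAP attacks the aliphatic carbonyl of 23 and the acylpyridinium acylates O8. No ketene-forming acid chloride is involved and the C8–O bond is not broken, so the α-centre of the acid and C8 keep their configuration.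

Step 16
Reactants: 24 8-O-[(2S)-2-methylbutanoyl] 9-O-triethylsilyl lactone
Product: 25 8-O-[(2S)-2-methylbutanoyl] 9-hydroxy lactone
Conditions: PPTS (0.2 equiv), MeOH/CH2Cl2 1:1, 0 °C
Reagents that add atoms: none
Why: Acid-catalysed methanolysis cleaves the primary triethylsilyl ether far faster than the tert-butyldiphenylsilyl ether; the mildly acidic medium disfavours migration of the acyl group from O8 to O9.

Step 17
Reactants: 25 8-O-[(2S)-2-methylbutanoyl] 9-hydroxy lactone
Product: 26 seco iodoalkene aldehyde
Conditions: Dess–Martin periodinane, CH2Cl2, 0 °C to rt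
Reagents that add atoms: none
Why: Dess–Martin oxidation (ligand exchange at iodine, then removal of the carbinol hydrogen) gives the C9 aldehyde without base, so C8, now α to a carbonyl, is not epimerised; 26 is used crude.

Step 18
Reactants: 26 seco iodoalkene aldehyde
Product: 28 14-O-tert-butyldiphenylsilyl 14-hydroxy analogue of 30, via alkenylchromium dichloride 27 (not isolated)
Conditions: CrCl2 (10 equiv), NiCl2 (0.1 equiv), DMSO/THF, 0.002 M, slow addition of 26, rt
Reagents that add atoms: none
Why: CrCl2 reduces NiCl2 to zerovalent nickel, which inserts into the C10–I bond; transmetalation to trivalent chromium gives 27 with retention of the alkene geometry and returns the nickel salt to the cycle. The C10–Cr bond then adds 1,2 to the C9 aldehyde and forms C9–C10; the closest known reaction type is the Nozaki–Hiyama–Kishi macrocyclisation of an alkenyl iodide onto an aldehyde. The ten-membered carbocycle closes in a 10-exo-trig mode, the attacked C=O bond staying outside the new ring. The new centre C9 is under substrate control: the C8 centre and the trans lactone restrict the conformation of the closing chain, and coordination of the oxophilic trivalent chromium to both the aldehyde oxygen and the C8 acyloxy group should put C10 on the face that gives the syn (threo) 8,9-relationship, against the open Felkin preference. The step needs chemoselectivity for the aldehyde over the lactone, the ester and the methylene Michael acceptor, which the low basicity and nucleophilicity of an alkenylchromium secure. It also needs cyclisation to outrun oligomerisation, which high dilution and three turn elements (two cis alkenes and the lactone) favour. The in-ring cis geometry of C1=C10 is that of the (Z)-iodide, iodine standing where C9 ends up.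

Step 19
Reactants: 28 14-O-tert-butyldiphenylsilyl 14-hydroxy analogue of 30
Product: 29 9,14-diol (14-hydroxy analogue of 30)
Conditions: HF·pyridine, pyridine, THF, 0 °C to rt
Reagents that add atoms: none
Why: Fluoride-induced desilylation through pentacoordinate silicon; buffered HF·pyridine stays on the acidic side, which disfavours acyl migration and conjugate addition to the methylene lactone.

Step 20
Reactants: 29 9,14-diol (14-hydroxy analogue of 30)
Product: 30 target germacranolide
Conditions: TEMPO (0.2 equiv), PhI(OAc)2 (1.2 equiv), CH2Cl2, rt
Reagents that add atoms: none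
Why: Oxoammonium oxidation is far faster for the unhindered primary allylic C14 alcohol than for the secondary C9 alcohol flanked by C8 and the fully substituted C10, and it stops at the enal; no stereocentre is touched.

## Compound list

1 | nerol, (2Z)-3,7-dimethylocta-2,6-dien-1-ol | CC(C)=CCC/C(C)=C\CO | starting material
2 | neryl acetate, (2Z)-3,7-dimethylocta-2,6-dien-1-yl acetate | CC(=O)OC/C=C(/C)CCC=C(C)C | intermediate
3 | (2Z)-6,7-epoxy-3,7-dimethyloct-2-en-1-yl acetate (racemic at the epoxide carbon) | CC(=O)OC/C=C(/C)CCC1OC1(C)C | intermediate
4 | (2Z)-6,7-dihydroxy-3,7-dimethyloct-2-en-1-yl acetate (racemic, not isolated) | CC(=O)OC/C=C(/C)CCC(O)C(C)(C)O | intermediate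
5 | (2Z)-3-methyl-6-oxohex-2-en-1-yl acetate | CC(=O)OC/C=C(/C)CCC=O | intermediate
6 | (triphenylphosphoranylidene)acetaldehyde | O=CC=P(c1ccccc1)(c1ccccc1)c1ccccc1 | starting material
7 | (2Z,6E)-3-methyl-8-oxoocta-2,6-dien-1-yl acetate | CC(=O)OC/C=C(/C)CC/C=C/C=O | intermediate
8 | (2Z,6Z)-7-iodo-3-methyl-8-oxoocta-2,6-dien-1-yl acetate | CC(=O)OC/C=C(/C)CC/C=C(\I)C=O | intermediate
9 | (2Z,6Z)-8-hydroxy-7-iodo-3-methylocta-2,6-dien-1-yl acetate | CC(=O)OC/C=C(/C)CC/C=C(\I)CO | intermediate
10 | (2Z,6Z)-8-[(tert-butyldiphenylsilyl)oxy]-7-iodo-3-methylocta-2,6-dien-1-yl acetate | CC(=O)OC/C=C(/C)CC/C=C(\I)CO[Si](c1ccccc1)(c1ccccc1)C(C)(C)C | intermediate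
11 | (2Z,6Z)-8-[(tert-butyldiphenylsilyl)oxy]-7-iodo-3-methylocta-2,6-dien-1-ol | OC/C=C(/C)CC/C=C(\I)CO[Si](c1ccccc1)(c1ccccc1)C(C)(C)C | intermediate
12 | (2Z,6Z)-8-[(tert-butyldiphenylsilyl)oxy]-7-iodo-3-methylocta-2,6-dienal | O=C/C=C(/C)CC/C=C(\I)CO[Si](c1ccccc1)(c1ccccc1)C(C)(C)C | intermediate
13 | (R)-2,3-O-isopropylideneglyceraldehyde | O=C[C@H]1COC(C)(C)O1 | starting material
14 | ethyl acrylate | C=CC(=O)OCC | starting material
15 | ethyl 2-{[(4R)-2,2-dimethyl-1,3-dioxolan-4-yl](hydroxy)methyl}prop-2-enoate (both carbinol epimers) | C=C(C(=O)OCC)C(O)[C@H]1COC(C)(C)O1 | intermediate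
16 | ethyl (2Z)-2-(bromomethyl)-3-[(4S)-2,2-dimethyl-1,3-dioxolan-4-yl]prop-2-enoate | CCOC(=O)/C(CBr)=C/[C@H]1COC(C)(C)O1 | intermediate
17 | allylchromium dichloride from 16: CrCl2 on C13 in place of bromine, trivalent chromium; the alkene isomers interconvert and the reacting one (C8 trans to C13) is drawn; not isolated | CCOC(=O)/C(C[Cr](Cl)Cl)=C\[C@H]1COC(C)(C)O1 | intermediate
18 | anti hydroxy ester: ethyl 2-methylene ester (C12, C11=C13) with C7 bearing the (4S)-dioxolanyl group (C8, C9) and C6 bearing OH and the iodo-dienyl chain; C6, C7, C8 as in 30; not isolated | C=C(C(=O)OCC)[C@@H]([C@H](O)/C=C(/C)CC/C=C(\I)CO[Si](c1ccccc1)(c1ccccc1)C(C)(C)C)[C@H]1COC(C)(C)O1 | intermediate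
19 | trans α-methylene-γ-butyrolactone (H6/H7 trans) bearing at C6 the (1Z,5Z)-7-[(tert-butyldiphenylsilyl)oxy]-6-iodo-2-methylhepta-1,5-dienyl chain and at C7 the (4S)-2,2-dimethyl-1,3-dioxolan-4-yl group; C6, C7, C8 as in 30 | C=C1C(=O)O[C@H](/C=C(/C)CC/C=C(\I)CO[Si](c2ccccc2)(c2ccccc2)C(C)(C)C)[C@H]1[C@H]1COC(C)(C)O1 | intermediate
20 | 8,9-diol lactone (acetonide of 19 removed) | C=C1C(=O)O[C@H](/C=C(/C)CC/C=C(\I)CO[Si](c2ccccc2)(c2ccccc2)C(C)(C)C)[C@H]1[C@H](O)CO | intermediate
21 | 9-O-triethylsilyl ether of 20 (8-OH free) | C=C1C(=O)O[C@H](/C=C(/C)CC/C=C(\I)CO[Si](c2ccccc2)(c2ccccc2)C(C)(C)C)[C@H]1[C@H](O)CO[Si](CC)(CC)CC | intermediate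
22 | (S)-2-methylbutanoic acid | CC[C@H](C)C(=O)O | starting material
23 | (2S)-2-methylbutanoic 2,4,6-trichlorobenzoic anhydride (not isolated) | CC[C@H](C)C(=O)OC(=O)c1c(Cl)cc(Cl)cc1Cl | intermediate
24 | 8-O-[(2S)-2-methylbutanoyl] 9-O-triethylsilyl lactone | C=C1C(=O)O[C@H](/C=C(/C)CC/C=C(\I)CO[Si](c2ccccc2)(c2ccccc2)C(C)(C)C)[C@H]1[C@H](OC(=O)[C@@H](C)CC)CO[Si](CC)(CC)CC | intermediate
25 | 8-O-[(2S)-2-methylbutanoyl] 9-hydroxy lactone | C=C1C(=O)O[C@H](/C=C(/C)CC/C=C(\I)CO[Si](c2ccccc2)(c2ccccc2)C(C)(C)C)[C@H]1[C@H](OC(=O)[C@@H](C)CC)CO | intermediate
26 | seco iodoalkene aldehyde: C9 aldehyde, C8 (2S)-2-methylbutanoate, trans α-methylene lactone, (Z)-C10 iodide, C14 tert-butyldiphenylsilyl ether | C=C1C(=O)O[C@H](/C=C(/C)CC/C=C(\I)CO[Si](c2ccccc2)(c2ccccc2)C(C)(C)C)[C@H]1[C@H](OC(=O)[C@@H](C)CC)C=O | intermediate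
27 | alkenylchromium dichloride from 26: CrCl2 on C10 in place of iodine, trivalent chromium, alkene geometry retained; not isolated | C=C1C(=O)O[C@H](/C=C(/C)CC/C=C(\[Cr](Cl)Cl)CO[Si](c2ccccc2)(c2ccccc2)C(C)(C)C)[C@H]1[C@H](OC(=O)[C@@H](C)CC)C=O | intermediate
28 | 14-O-tert-butyldiphenylsilyl 14-hydroxy analogue of 30 (ten-membered ring closed, 9-hydroxyl syn to the C8 ester) | C=C1C(=O)O[C@@H]2/C=C(/C)CC/C=C(/CO[Si](c3ccccc3)(c3ccccc3)C(C)(C)C)[C@H](O)[C@@H](OC(=O)[C@@H](C)CC)[C@@H]12 | intermediate
29 | 9,14-diol: 14-hydroxy analogue of 30 | C=C1C(=O)O[C@@H]2/C=C(/C)CC/C=C(/CO)[C@H](O)[C@@H](OC(=O)[C@@H](C)CC)[C@@H]12 | intermediate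
30 | (6R,7S,8S,9S)-9-hydroxy-8-[(2S)-2-methylbutanoyloxy]-14-oxogermacra-1(10)E,4Z,11(13)-trien-12,6-olide | C=C1C(=O)O[C@@H]2/C=C(/C)CC/C=C(/C=O)[C@H](O)[C@@H](OC(=O)[C@@H](C)CC)[C@@H]12 | target

## Step count and least certain steps

Total step count: 20. Longest linear sequence: 18 steps (steps 1–9 and 12–20, from 1); steps 10 and 11 form the two-step branch to 16.

Step 18 (key step). The most likely failure is poor facial selectivity at the C9 aldehyde. Chelation by an acyloxy group is weak, and an open approach with the C8–O bond anti to the incoming C10 would give the 9-epimer. Intermolecular coupling can also compete if the chain ends are not held close. The fallback sets out from 26 and comes back at 28. The cyclisation is run as in step 18, and the 9-epimeric alcohol F1 is oxidised with Dess–Martin periodinane to the ring enone F2. F2 is reduced with NaBH4/CeCl3·7H2O at −78 °C. C9 is then set by delivery of a small hydride to the outer face of a ring ketone and no longer by C–C bond formation.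

Step 12. The most likely failure is erosion of the two selectivities the step must deliver together. Syn addition can occur through the allylchromium isomer with C8 cis to the metallated C13; this isomer forms first from 16, keeps the ester conjugated, and would end in the cis lactone. The facial bias from the dioxolane may also be weak. The fallback sets out from 13 (with 12 as partner) and comes back at 19.
- Ohira–Bestmann homologation of 13 gives the alkyne F3.
- Deprotonation with n-BuLi and ethyl chloroformate gives the ynoate F4.
- Conjugate hydroalumination with DIBAL-H/HMPA (hydride and aluminium add syn) and alkylation of the alkenylalane with ICH2Bpin give the allylboronate F5, in which C8 is fixed trans to the CH2B group and cannot isomerise.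
- Addition of F5 to 12 (toluene, 60–80 °C, with Sc(OTf)3 as catalyst if needed) runs through a closed chair in which C8 must be equatorial, so the anti adduct and, after PPTS, the trans lactone 19 follow from the reagent geometry. The shorter bonds of the boron transition state should also sharpen the induction from C8.

Step 16. The most likely failure is migration of the acyl group from O8 to the freed O9 through a five-membered orthoester-type intermediate, or attack of O9 on neighbouring carbonyl groups, while the hydroxy ester is handled. The fallback sets out from 24 and comes back at 26, leaving out 25. Under Swern conditions ((COCl)2, DMSO, CH2Cl2, −78 to −30 °C, then i-Pr2NEt) the chlorosulfonium salt cleaves the primary triethylsilyl ether and the alkoxysulfonium is deprotonated to the aldehyde. A free 9-hydroxy 8-ester is never present, and the tert-butyldiphenylsilyl ether is inert. No new compound is made (F0).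

Step 4. The most likely failure is a second olefination, because product 7 is itself an aldehyde, together with sluggish reaction of the stabilised ylide and aldol side reactions of the enolisable aldehyde at 80 °C. The fallback sets out from 5 and comes back at 7. Wittig reaction of 5 with the non-stabilised ylide from (1,3-dioxolan-2-ylmethyl)triphenylphosphonium bromide (NaHMDS, THF, −78 °C) gives the alkenyl dioxolane F6 as an alkene mixture. Oxalic acid in wet THF hydrolyses the acetal and equilibrates the enal to the E isomer 7. The masked formyl group cannot be olefinated a second time.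

## Further compounds

F1 | step 18 | 9-epimer of 28 (9-hydroxyl anti to the C8 ester) | C=C1C(=O)O[C@@H]2/C=C(/C)CC/C=C(/CO[Si](c3ccccc3)(c3ccccc3)C(C)(C)C)[C@@H](O)[C@@H](OC(=O)[C@@H](C)CC)[C@@H]12
F2 | step 18 | 9-oxo analogue of 28 (ring enone) | C=C1C(=O)O[C@@H]2/C=C(/C)CC/C=C(/CO[Si](c3ccccc3)(c3ccccc3)C(C)(C)C)C(=O)[C@@H](OC(=O)[C@@H](C)CC)[C@@H]12
F3 | step 12 | (4S)-4-ethynyl-2,2-dimethyl-1,3-dioxolane | C#C[C@H]1COC(C)(C)O1
F4 | step 12 | ethyl 3-[(4S)-2,2-dimethyl-1,3-dioxolan-4-yl]prop-2-ynoate | CCOC(=O)C#C[C@H]1COC(C)(C)O1
F5 | step 12 | ethyl (2Z)-3-[(4S)-2,2-dimethyl-1,3-dioxolan-4-yl]-2-[(4,4,5,5-tetramethyl-1,3,2-dioxaborolan-2-yl)methyl]prop-2-enoate (C8 cis to the ester) | CCOC(=O)/C(CB1OC(C)(C)C(C)(C)O1)=C\[C@H]1COC(C)(C)O1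
F0 | step 16 | none | none
F6 | step 4 | (2Z)-6-(1,3-dioxolan-2-yl)-3-methylhexa-2,5-dien-1-yl acetate (mixture at the new alkene) | CC(=O)OC/C=C(/C)CCC=CC1OCCO1
A1 | alternative 1 | 9,14-bis-O-tert-butyldimethylsilyl 14-hydroxy analogue of the target | C=C1C(=O)O[C@@H]2/C=C(/C)CC/C=C(/CO[Si](C)(C)C(C)(C)C)[C@H](O[Si](C)(C)C(C)(C)C)[C@@H](OC(=O)[C@@H](C)CC)[C@@H]12
A2 | alternative 1 | ten-membered carbocycle with C7 ethynyl, free C6 hydroxyl, C8 ester, C9 and C14 tert-butyldimethylsilyl ethers | C#C[C@H]1[C@H](O)/C=C(/C)CC/C=C(/CO[Si](C)(C)C(C)(C)C)[C@H](O[Si](C)(C)C(C)(C)C)[C@H]1OC(=O)[C@@H](C)CC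
A3 | alternative 2 | ten-membered carbocycle with C7 ethynyl, C6 triethylsilyl ether, C8 ester, C9 and C14 tert-butyldimethylsilyl ethers | C#C[C@H]1[C@H](O[Si](CC)(CC)CC)/C=C(/C)CC/C=C(/CO[Si](C)(C)C(C)(C)C)[C@H](O[Si](C)(C)C(C)(C)C)[C@H]1OC(=O)[C@@H](C)CC
A4 | alternative 2 | eleven-membered secondary amine with NH between C2 and C3, otherwise as A3 | C#C[C@H]1[C@H](O[Si](CC)(CC)CC)/C=C(/C)CNC/C=C(/CO[Si](C)(C)C(C)(C)C)[C@H](O[Si](C)(C)C(C)(C)C)[C@H]1OC(=O)[C@@H](C)CC
A5 | alternative 3 | 8-hydroxy-9-oxo germacranolide with α-methylene lactone and C14 tert-butyldimethylsilyl ether | C=C1C(=O)O[C@@H]2/C=C(/C)CC/C=C(/CO[Si](C)(C)C(C)(C)C)C(=O)[C@@H](O)[C@@H]12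
A6 | alternative 3 | thirteen-membered keto ether: butenolide (C7=C11) whose C13 is linked through oxygen to C8H2 next to the C9 ketone | O=C1O[C@@H]2/C=C(/C)CC/C=C(/CO[Si](C)(C)C(C)(C)C)C(=O)COCC1=C2
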